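**Plan**

- Cuts, in labdane numbering (C18 = ester carbon on C4, C19 and C20 = 4β- and 10β-methyl, C17 on C8, C11–C16 = side chain): C14–OOH, C13–C14, C11–C12, then C9–C10 (ring B), the lactone C8=C9 and C6–C7, leaving a ring A enal.
- Forward: ring A from methyl 2-oxocyclohexanecarboxylate; a 6-(cyclohexenyl)dihydropyranone by allylboration, acryloylation and ring-closing metathesis; ring B by Ireland–Claisen ring contraction; hydration, hydroboration and chain extension to a methyl ketone; Nozaki–Hiyama–Kishi union with a butenolide aldehyde; hydroperoxide last.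
- Enabling feature: C9–C10 joins the side-chain methine to the quaternary ring-fusion carbon, and the 6α-oxygen on C6 is allylic to the ring A C5=C10 alkene, so a lactone C6–O bond can pass its configuration to C10 while ring B closes.
- Stereochemistry: C4 by auxiliary-controlled methylation; C6 by reagent-controlled allylboration; C10 by the sigmatropic shift, C9 then corrected by protonation; C8, C5 and C6 by α-face hydration and hydroboration anti to the β-methyls; C14 by catalyst-controlled reduction, then SN2 inversion; the butenolide carbon from (S)-3-hydroxydihydrofuran-2(3H)-one.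

Key step: step 9

Assumption: in step 2 the HMPA-solvated lithioenamine of the L-valine ester is taken to be methylated on the face that gives the 1R ketone; if the sense is the reverse, the THF-solvated variant of the same enamine is used and nothing downstream changes.

**Step 1**
Reactants: 1 methyl 2-oxocyclohexane-1-carboxylate; 2 L-valine tert-butyl ester
Product: 3 valine-derived enamino ester
Conditions: BF3·OEt2 (cat.), benzene, reflux, Dean–Stark trap
Reagents that add atoms: none
Why: Acid-catalysed condensation of the β-keto ester with the primary amine, with azeotropic removal of water, gives the hydrogen-bonded enamino ester (enamine formation).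

**Step 2**
Reactants: 3 valine-derived enamino ester
Product: 5 methyl (1R)-1-methyl-2-oxocyclohexane-1-carboxylate, via methylated imine 4 (not isolated)
Conditions: LiN(i-Pr)2, toluene, −78 °C; HMPA; MeI, −78 °C; then 10% aq. citric acid, 25 °C
Reagents that add atoms: iodomethane, CI; water, O
Why: Methyl iodide should alkylate C4 on one face of the chelated lithioenamine (chiral-auxiliary enamine alkylation), and mild acid hydrolysis of the imine releases the ketone and the auxiliary.

**Step 3**
Reactants: 5 methyl (1R)-1-methyl-2-oxocyclohexane-1-carboxylate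
Product: 6 methyl (1R)-1,3-dimethyl-2-oxocyclohexane-1-carboxylate (both C3 epimers)
Conditions: LiN(i-Pr)2, THF, −78 °C; MeI, −78 → 0 °C
Reagents that add atoms: iodomethane, CI
Why: C10 is the only enolisable position, so kinetic enolate alkylation installs the future C20 methyl; the new centre is not controlled and becomes sp2 in step 4.

**Step 4**
Reactants: 6 methyl (1R)-1,3-dimethyl-2-oxocyclohexane-1-carboxylate
Product: 7 ring A enol triflate
Conditions: LiN(i-Pr)2, THF, −78 → 0 °C; PhNTf2, 0 → 25 °C
Reagents that add atoms: N-phenylbis(trifluoromethanesulfonimide), O=S(=O)(N(c1ccccc1)S(=O)(=O)C(F)(F)F)C(F)(F)F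
Why: Enolisation can only go toward the methyl-bearing carbon, and O-sulfonylation of the tetrasubstituted enolate gives the enol triflate (enol triflate formation).

**Step 5**
Reactants: 7 ring A enol triflate
Product: 8 methyl (1R)-2-formyl-1,3-dimethylcyclohex-2-ene-1-carboxylate
Conditions: Pd(PPh3)4 (cat.), CO (3 atm), Bu3SnH (slow addition), LiCl, THF, 50 °C
Reagents that add atoms: carbon monoxide, [C-]#[O+]
Why: Oxidative addition of zerovalent palladium to the C–OTf bond, CO insertion and hydride transfer from the stannane to the acylpalladium give the enal (palladium-catalysed reductive carbonylation of an enol triflate).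

**Step 6**
Reactants: 8 methyl (1R)-2-formyl-1,3-dimethylcyclohex-2-ene-1-carboxylate
Product: 10 (1S)-homoallylic alcohol, via diisopinocampheylborinate 9 (not isolated)
Conditions: (−)-Ipc2BOMe, methallylmagnesium chloride, Et2O, −78 → 25 °C; then 8, −78 → −40 °C; ethanolamine, 25 °C
Reagents that add atoms: methallylmagnesium chloride, C=C(C)C[Mg]Cl
Why: Allylboration through a closed chair transition state in which the isopinocampheyl groups derived from (+)-α-pinene direct the methallyl group to the Si face of the aldehyde should set C6 as S under reagent control, and the non-basic ethanolamine work-up avoids alkoxide attack on the C18 ester.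

**Step 7**
Reactants: 10 (1S)-homoallylic alcohol
Product: 11 acrylate ester
Conditions: acryloyl chloride, i-Pr2NEt, CH2Cl2, −20 → 0 °C
Reagents that add atoms: acryloyl chloride, C=CC(=O)Cl
Why: Acylation of the secondary alcohol with an acid chloride and a hindered amine (esterification), carried out without delay, also removes the hydroxyl that could lactonise onto the C18 ester.

**Step 8**
Reactants: 11 acrylate ester
Product: 12 (6S)-4-methyl-6-(ring A cyclohexenyl)-5,6-dihydropyran-2-one
Conditions: second-generation Grubbs catalyst (cat.), CH2Cl2 (high dilution), 40 °C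
Reagents that add atoms: none
Why: Ring-closing metathesis between the acrylate and the 1,1-disubstituted alkene closes the six-membered lactone with loss of ethylene, the tetrasubstituted ring A alkene being inert to the catalyst.

**Step 9**
Reactants: 12 (6S)-4-methyl-6-(ring A cyclohexenyl)-5,6-dihydropyran-2-one
Product: 15 octalin 9α-carboxylic acid with C5–C6 alkene and C8 exomethylene, via silyl ketene acetal 13 (not isolated), via silyl ester 14 (not isolated)
Conditions: LiN(i-Pr)2, t-BuMe2SiCl, DMPU, THF, −78 °C (lactone added last); then toluene, 100 °C; then 1 M HCl, THF, 25 °C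
Reagents that add atoms: none
Why: γ-Deprotonation at the C8 methyl (the C7 methylene is shielded by the bulky C6 substituent and the C18 ester has no α-hydrogen) with in situ O-silylation gives the exocyclic silyl dienol ether 13, in which the C9=C11 ketene acetal and the ring A C5=C10 alkene are joined through O and C6 as a 1,5-diene. On heating, a concerted [3,3] shift (Ireland–Claisen rearrangement of a lactone silyl ketene acetal, the known ring-contraction variant) breaks C6–O and forms C9–C10, and hydrolysis of silyl ester 14 gives the acid. Ring B closes by 6-endo attack of C9 on C10 of the ring A alkene inside a boat-shaped, bicyclo[2.2.2]octane-like array, the only geometry the lactone tether allows. C10 is set by suprafacial transfer of the 6S configuration: the tether holds C9 on the α face of ring A, anti to the 4β-methyl, so the C20 methyl ends β. C9 is fixed by the boat with its hydrogen pointing outward, which places the carboxyl α, trans to C20, and this is corrected in step 10. The step needs deprotonation at the methyl and not at C7, since a C7 anion would open the lactone by β-elimination; the internal silyl chloride quench at −78 °C traps the kinetic dienolate before proton transfer can occur.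

**Step 10**
Reactants: 15 octalin 9α-carboxylic acid
Product: 17 octalin 9β-carboxylic acid, via dilithium dienediolate 16 (not isolated)
Conditions: LiN(i-Pr)2 (2.5 equiv), DMPU, THF, −78 → 0 °C; then AcOH, THF, −78 °C
Reagents that add atoms: none
Why: The dilithium dienediolate makes C9 planar, and kinetic protonation should occur at the α-carbon (deconjugative protonation of an extended enolate) and from the α face, anti to the 10β-methyl, to give the 9β-carboxyl epimer.

**Step 11**
Reactants: 17 octalin 9β-carboxylic acid
Product: 18 8α-hydroxy acid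
Conditions: Mn(dpm)3 (cat.), PhSiH3, O2 (1 atm), i-PrOH/CH2Cl2, 0 °C
Reagents that add atoms: dioxygen, O=O
Why: In this Mukaiyama hydration, hydrogen-atom transfer to the 1,1-disubstituted alkene (much faster than to the hindered trisubstituted C5–C6 alkene) gives the tertiary C8 radical, which O2 should trap on the α face, anti to the syn-axial 10β-methyl and the 9β-carboxyl, before the silane reduces the peroxide to the 8α-alcohol.

**Step 12**
Reactants: 18 8α-hydroxy acid
Product: 20 6α,8α,11-triol, via C6 alkylborane 19 (not isolated)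
Conditions: BH3·THF (excess), THF, 0 → 40 °C; then NaBO3·4H2O, THF/H2O, 25 °C
Reagents that add atoms: sodium perborate, [Na+].[O-]B1OO1
Why: Borane reduces the carboxylic acid in preference to the hindered methyl ester and hydroborates the trisubstituted alkene with boron at C6 from the α face, away from the 10β- and 4β-methyls, so oxidation with retention should give 5α-H and 6α-OH (hydroboration–oxidation), the mild perborate limiting attack of the new hydroxyl on the C18 ester.

**Step 13**
Reactants: 20 6α,8α,11-triol
Product: 21 C11 aldehyde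
Conditions: 2,2,6,6-tetramethylpiperidin-1-oxyl (TEMPO, cat.), PhI(OAc)2, CH2Cl2, 25 °C
Reagents that add atoms: none
Why: Oxoammonium (TEMPO) oxidation is selective for the primary alcohol over the secondary and tertiary ones.

**Step 14**
Reactants: 21 C11 aldehyde
Product: 22 (E)-enone
Conditions: (MeO)2P(O)CH2C(O)CH3, LiCl, i-Pr2NEt, MeCN, 25 °C
Reagents that add atoms: dimethyl (2-oxopropyl)phosphonate, CC(=O)CP(=O)(OC)OC
Why: Horner–Wadsworth–Emmons olefination under mild LiCl/amine conditions gives the E-enone without exposing the β-hydroxy aldehyde to strong base.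

**Step 15**
Reactants: 22 (E)-enone
Product: 23 bis(triethylsilyl) ether of the enone
Conditions: Et3SiOTf, 2,6-lutidine, CH2Cl2, −78 → 0 °C
Reagents that add atoms: triethylsilyl trifluoromethanesulfonate, CC[Si](CC)(CC)OS(=O)(=O)C(F)(F)F
Why: The silyl triflate with 2,6-lutidine silylates the secondary and the tertiary alcohol (silyl ether formation), masking them for the later base, oxidation and sulfonylation steps and preventing hemiketal formation between the 8-hydroxyl and the C13 ketone.

**Step 16**
Reactants: 23 bis(triethylsilyl) ether of the enone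
Product: 24 saturated methyl ketone
Conditions: H2 (1 atm), Pd/C (cat.), EtOAc, 25 °C
Reagents that add atoms: none
Why: Heterogeneous hydrogenation saturates the conjugated C11–C12 alkene, the only alkene present.

**Step 17**
Reactants: 24 saturated methyl ketone
Product: 25 2-alkenyl triflate
Conditions: KN(SiMe3)2, THF, −78 °C; N-(5-chloropyridin-2-yl)-bis(trifluoromethanesulfonimide), −78 °C
Reagents that add atoms: N-(5-chloropyridin-2-yl)-bis(trifluoromethanesulfonimide), Clc1ccc(nc1)N(S(=O)(=O)C(F)(F)F)S(=O)(=O)C(F)(F)F
Why: Kinetic deprotonation by the bulky amide at −78 °C occurs at the methyl group, and the terminal enolate is trapped as the 2-alkenyl triflate (kinetic enol triflate formation).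

**Step 18**
Reactants: 26 (S)-3-hydroxydihydrofuran-2(3H)-one
Product: 27 (3S)-3,5-dihydroxypentan-2-one
Conditions: MeLi (2.1 equiv), THF, −78 °C; AcOH, −78 °C
Reagents that add atoms: methyllithium, [Li]C
Why: The first equivalent forms the alkoxide and the second adds to the lactone carbonyl, the tetrahedral lithium hemiketal persisting at −78 °C so that only one methyl enters (organolithium mono-addition to a lactone) and the stereocentre is untouched.

**Step 19**
Reactants: 27 (3S)-3,5-dihydroxypentan-2-one
Product: 28 (3S)-5-(tert-butyldimethylsilyloxy)-3-hydroxypentan-2-one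
Conditions: t-BuMe2SiCl (1.05 equiv), imidazole, CH2Cl2, −20 → 0 °C
Reagents that add atoms: tert-butyldimethylsilyl chloride, CC(C)(C)[Si](C)(C)Cl
Why: The primary hydroxyl of the open-chain form is silylated much faster than the secondary α-hydroxyl (selective silylation).

**Step 20**
Reactants: 28 (3S)-5-(tert-butyldimethylsilyloxy)-3-hydroxypentan-2-one
Product: 29 (5S)-5-[2-(tert-butyldimethylsilyloxy)ethyl]-4-methylfuran-2(5H)-one
Conditions: Ph3P=C=C=O, toluene, 90 °C
Reagents that add atoms: (triphenylphosphoranylidene)ketene, O=C=C=P(c1ccccc1)(c1ccccc1)c1ccccc1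
Why: The ylide acylates the α-hydroxyl to a phosphoranylidene ester, which closes the butenolide by intramolecular Wittig reaction with the neighbouring ketone without touching the carbinol stereocentre.

**Step 21**
Reactants: 29 (5S)-5-[2-(tert-butyldimethylsilyloxy)ethyl]-4-methylfuran-2(5H)-one
Product: 30 (5S)-5-(2-hydroxyethyl)-4-methylfuran-2(5H)-one
Conditions: HF·pyridine, THF, 0 °C
Reagents that add atoms: none
Why: Fluoride cleavage of the primary silyl ether under non-basic conditions leaves the base-sensitive butenolide intact (desilylation).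

**Step 22**
Reactants: 30 (5S)-5-(2-hydroxyethyl)-4-methylfuran-2(5H)-one
Product: 31 [(2S)-3-methyl-5-oxo-2,5-dihydrofuran-2-yl]acetaldehyde
Conditions: Dess–Martin periodinane, CH2Cl2, 0 → 25 °C
Reagents that add atoms: none
Why: Dess–Martin oxidation gives the aldehyde without base, avoiding β-elimination of the acyloxy group and epimerisation at the butenolide carbon.

**Step 23**
Reactants: 25 2-alkenyl triflate; 31 [(2S)-3-methyl-5-oxo-2,5-dihydrofuran-2-yl]acetaldehyde
Product: 32 C14 allylic alcohol (both C14 epimers)
Conditions: CrCl2 (excess), NiCl2 (cat.), DMF, 25 °C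
Reagents that add atoms: none
Why: In the Nozaki–Hiyama–Kishi coupling, nickel inserts into the alkenyl triflate and the alkenylchromium species formed by transmetallation adds chemoselectively to the aldehyde; little control at C14 is expected, so both epimers are carried on.

**Step 24**
Reactants: 32 C14 allylic alcohol (both C14 epimers)
Product: 33 C14 enone
Conditions: Dess–Martin periodinane, NaHCO3, CH2Cl2, 0 °C
Reagents that add atoms: none
Why: Dess–Martin oxidation of the allylic alcohols converges both C14 epimers on one enone under buffered, non-basic conditions that spare the β-acyloxy ketone.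

**Step 25**
Reactants: 33 C14 enone
Product: 34 (14R)-allylic alcohol
Conditions: (S)-1-methyl-3,3-diphenyltetrahydro-1H,3H-pyrrolo[1,2-c][1,3,2]oxazaborole (cat.), catecholborane, toluene, −78 °C
Reagents that add atoms: none
Why: In the Corey–Bakshi–Shibata reduction the oxazaborolidine binds the ketone with the α-branched alkenyl group as the large substituent and should deliver hydride to give the 14R alcohol under catalyst control.

**Step 26**
Reactants: 34 (14R)-allylic alcohol
Product: 36 (14S)-hydroperoxide bis(triethylsilyl) ether, via allylic mesylate 35 (not isolated)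
Conditions: MsCl, Et3N, CH2Cl2, −60 °C; then anhydrous H2O2 in Et2O, −60 → −20 °C
Reagents that add atoms: hydrogen peroxide, OO
Why: The alcohol is activated as its mesylate and displaced by hydrogen peroxide in an SN2 reaction that should invert C14 to the 14S hydroperoxide (sulfonate displacement by H2O2), low temperature and the absence of strong base being chosen to suppress ionisation and protect the butenolide.

**Step 27**
Reactants: 36 (14S)-hydroperoxide bis(triethylsilyl) ether
Product: 37 target hydroperoxide CNP0324515.1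
Conditions: HF·pyridine, pyridine, THF, 0 → 25 °C
Reagents that add atoms: none
Why: Buffered fluoride removes both triethylsilyl ethers (desilylation) without touching the hydroperoxide, the butenolide or the methyl ester.

**Compound list**

1 | methyl 2-oxocyclohexane-1-carboxylate | COC(=O)C1CCCCC1=O | starting material
2 | L-valine tert-butyl ester, tert-butyl (2S)-2-amino-3-methylbutanoate | CC(C)[C@H](N)C(=O)OC(C)(C)C | starting material
3 | methyl 2-{[(2S)-1-tert-butoxy-3-methyl-1-oxobutan-2-yl]amino}cyclohex-1-ene-1-carboxylate | COC(=O)C1=C(N[C@@H](C(C)C)C(=O)OC(C)(C)C)CCCC1 | intermediate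
4 | methyl (1R)-2-{[(2S)-1-tert-butoxy-3-methyl-1-oxobutan-2-yl]imino}-1-methylcyclohexane-1-carboxylate | COC(=O)[C@]1(C)CCCCC1=N[C@@H](C(C)C)C(=O)OC(C)(C)C | intermediate (not isolated)
5 | methyl (1R)-1-methyl-2-oxocyclohexane-1-carboxylate | O=C1CCCC[C@@]1(C)C(=O)OC | intermediate
6 | methyl (1R)-1,3-dimethyl-2-oxocyclohexane-1-carboxylate (both C3 epimers) | O=C1C(C)CCC[C@@]1(C)C(=O)OC | intermediate
7 | methyl (1R)-1,3-dimethyl-2-{[(trifluoromethyl)sulfonyl]oxy}cyclohex-2-ene-1-carboxylate | FC(F)(F)S(=O)(=O)OC1=C(C)CCC[C@@]1(C)C(=O)OC | intermediate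
8 | methyl (1R)-2-formyl-1,3-dimethylcyclohex-2-ene-1-carboxylate | O=CC1=C(C)CCC[C@@]1(C)C(=O)OC | intermediate
9 | diisopinocampheylborinate of alcohol 10 (isopinocampheyl groups from (+)-α-pinene) | C=C(C)C[C@H](OB([C@@H]1C[C@@H]2C[C@H]([C@H]1C)C2(C)C)[C@@H]1C[C@@H]2C[C@H]([C@H]1C)C2(C)C)C1=C(C)CCC[C@@]1(C)C(=O)OC | intermediate (not isolated)
10 | methyl (1R)-2-[(1S)-1-hydroxy-3-methylbut-3-en-1-yl]-1,3-dimethylcyclohex-2-ene-1-carboxylate | C=C(C)C[C@H](O)C1=C(C)CCC[C@@]1(C)C(=O)OC | intermediate
11 | methyl (1R)-2-[(1S)-1-(acryloyloxy)-3-methylbut-3-en-1-yl]-1,3-dimethylcyclohex-2-ene-1-carboxylate | C=CC(=O)O[C@@H](CC(C)=C)C1=C(C)CCC[C@@]1(C)C(=O)OC | intermediate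
12 | methyl (1R)-1,3-dimethyl-2-[(2S)-4-methyl-6-oxo-3,6-dihydro-2H-pyran-2-yl]cyclohex-2-ene-1-carboxylate | O=C1C=C(C)C[C@H](O1)C2=C(C)CCC[C@@]2(C)C(=O)OC | intermediate (key-step precursor)
13 | methyl (1R)-2-[(2S)-6-(tert-butyldimethylsilyloxy)-4-methylidene-3,4-dihydro-2H-pyran-2-yl]-1,3-dimethylcyclohex-2-ene-1-carboxylate | C=C1C=C(O[Si](C)(C)C(C)(C)C)O[C@@H](C1)C2=C(C)CCC[C@@]2(C)C(=O)OC | intermediate (not isolated)
14 | tert-butyldimethylsilyl ester of acid 15 | CC(C)(C)[Si](C)(C)OC(=O)[C@H]1[C@@]2(C)CCC[C@@](C)(C(=O)OC)C2=CCC1=C | intermediate (not isolated)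
15 | (1R,5R,8aR)-5-(methoxycarbonyl)-5,8a-dimethyl-2-methylidene-1,2,3,5,6,7,8,8a-octahydronaphthalene-1-carboxylic acid (9α-carboxyl, 10β-methyl) | OC(=O)[C@H]1[C@@]2(C)CCC[C@@](C)(C(=O)OC)C2=CCC1=C | intermediate (key-step product)
16 | dilithium dienediolate of acid 15 (C9 planar) | [Li]OC(O[Li])=C1[C@@]2(C)CCC[C@@](C)(C(=O)OC)C2=CCC1=C | intermediate (not isolated)
17 | (1S,5R,8aR)-5-(methoxycarbonyl)-5,8a-dimethyl-2-methylidene-1,2,3,5,6,7,8,8a-octahydronaphthalene-1-carboxylic acid (9β-carboxyl) | OC(=O)[C@@H]1[C@@]2(C)CCC[C@@](C)(C(=O)OC)C2=CCC1=C | intermediate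
18 | (1R,2R,5R,8aR)-2-hydroxy-5-(methoxycarbonyl)-2,5,8a-trimethyl-1,2,3,5,6,7,8,8a-octahydronaphthalene-1-carboxylic acid (8α-OH, 8β-methyl, 9β-carboxyl, C5=C6) | OC(=O)[C@@H]1[C@@]2(C)CCC[C@@](C)(C(=O)OC)C2=CC[C@@]1(C)O | intermediate
19 | C6 alkylborane: trans-decalin with 6α-BH2, 5α-H, 8α-OH, 9β-CH2OH (drawn without the O–B bonds at C8 and C11 present before work-up) | OC[C@@H]1[C@@]2(C)CCC[C@@](C)(C(=O)OC)[C@@H]2[C@@H](B)C[C@@]1(C)O | intermediate (not isolated)
20 | triol: trans-decalin with 4α-CO2Me, 4β-methyl, 5α-H, 6α-OH, 8α-OH, 8β-methyl, 9β-CH2OH, 10β-methyl | OC[C@@H]1[C@@]2(C)CCC[C@@](C)(C(=O)OC)[C@@H]2[C@@H](O)C[C@@]1(C)O | intermediate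
21 | aldehyde: as 20 with 9β-CHO | O=C[C@@H]1[C@@]2(C)CCC[C@@](C)(C(=O)OC)[C@@H]2[C@@H](O)C[C@@]1(C)O | intermediate
22 | enone: as 20 with 9β-[(E)-3-oxobut-1-en-1-yl] | CC(=O)/C=C/[C@@H]1[C@@]2(C)CCC[C@@](C)(C(=O)OC)[C@@H]2[C@@H](O)C[C@@]1(C)O | intermediate
23 | 6α,8α-bis(triethylsilyloxy) enone | CC(=O)/C=C/[C@@H]1[C@@]2(C)CCC[C@@](C)(C(=O)OC)[C@@H]2[C@@H](O[Si](CC)(CC)CC)C[C@@]1(C)O[Si](CC)(CC)CC | intermediate
24 | 6α,8α-bis(triethylsilyloxy) decalin with 9β-(3-oxobutyl) | CC(=O)CC[C@@H]1[C@@]2(C)CCC[C@@](C)(C(=O)OC)[C@@H]2[C@@H](O[Si](CC)(CC)CC)C[C@@]1(C)O[Si](CC)(CC)CC | intermediate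
25 | 6α,8α-bis(triethylsilyloxy) decalin with 9β-[3-(trifluoromethylsulfonyloxy)but-3-en-1-yl] | C=C(OS(=O)(=O)C(F)(F)F)CC[C@@H]1[C@@]2(C)CCC[C@@](C)(C(=O)OC)[C@@H]2[C@@H](O[Si](CC)(CC)CC)C[C@@]1(C)O[Si](CC)(CC)CC | intermediate
26 | (S)-3-hydroxydihydrofuran-2(3H)-one | O[C@H]1CCOC1=O | starting material
27 | (3S)-3,5-dihydroxypentan-2-one (in equilibrium with its cyclic hemiketal) | CC(=O)[C@@H](O)CCO | intermediate
28 | (3S)-5-(tert-butyldimethylsilyloxy)-3-hydroxypentan-2-one | CC(=O)[C@@H](O)CCO[Si](C)(C)C(C)(C)C | intermediate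
29 | (5S)-5-[2-(tert-butyldimethylsilyloxy)ethyl]-4-methylfuran-2(5H)-one | CC1=CC(=O)O[C@H]1CCO[Si](C)(C)C(C)(C)C | intermediate
30 | (5S)-5-(2-hydroxyethyl)-4-methylfuran-2(5H)-one | CC1=CC(=O)O[C@H]1CCO | intermediate
31 | [(2S)-3-methyl-5-oxo-2,5-dihydrofuran-2-yl]acetaldehyde | CC1=CC(=O)O[C@H]1CC=O | intermediate
32 | C14 allylic alcohol (both C14 epimers): bis(triethylsilyl) decalin with chain CH2CH2C(=CH2)CH(OH)CH2-[(2S)-butenolide] | C=C(CC[C@@H]1[C@@]2(C)CCC[C@@](C)(C(=O)OC)[C@@H]2[C@@H](O[Si](CC)(CC)CC)C[C@@]1(C)O[Si](CC)(CC)CC)C(O)C[C@@H]1OC(=O)C=C1C | intermediate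
33 | C14 ketone (α-methylene ketone) | C=C(CC[C@@H]1[C@@]2(C)CCC[C@@](C)(C(=O)OC)[C@@H]2[C@@H](O[Si](CC)(CC)CC)C[C@@]1(C)O[Si](CC)(CC)CC)C(=O)C[C@@H]1OC(=O)C=C1C | intermediate
34 | (14R)-allylic alcohol | C=C(CC[C@@H]1[C@@]2(C)CCC[C@@](C)(C(=O)OC)[C@@H]2[C@@H](O[Si](CC)(CC)CC)C[C@@]1(C)O[Si](CC)(CC)CC)[C@@H](C[C@@H]1OC(=O)C=C1C)O | intermediate
35 | (14R)-allylic methanesulfonate | C=C(CC[C@@H]1[C@@]2(C)CCC[C@@](C)(C(=O)OC)[C@@H]2[C@@H](O[Si](CC)(CC)CC)C[C@@]1(C)O[Si](CC)(CC)CC)[C@@H](C[C@@H]1OC(=O)C=C1C)OS(C)(=O)=O | intermediate (not isolated)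
36 | (14S)-hydroperoxide, 6α,8α-bis(triethylsilyl) ether | C=C(CC[C@@H]1[C@@]2(C)CCC[C@@](C)(C(=O)OC)[C@@H]2[C@@H](O[Si](CC)(CC)CC)C[C@@]1(C)O[Si](CC)(CC)CC)[C@H](C[C@@H]1OC(=O)C=C1C)OO | intermediate
37 | target CNP0324515.1 (labdane numbering 4R,5R,6S,8R,9R,10S,14S; butenolide carbon S) | C=C(CC[C@@H]1[C@@]2(C)CCC[C@@](C)(C(=O)OC)[C@@H]2[C@@H](O)C[C@@]1(C)O)[C@H](C[C@@H]1OC(=O)C=C1C)OO | target

**Step count and risks**

Total: 27 steps. Longest linear sequence: 22 steps (steps 1–17 and 23–27); the butenolide aldehyde 31 takes 5 steps (18–22).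

Steps most likely to fail:

1. Step 9. The base may remove a C7 hydrogen instead of a C8-methyl hydrogen, after which the lactone would open by β-elimination to a dienoate; the boat shift that builds a quaternary carbon next to another may also be too slow to compete with loss of the ketene acetal. Fallback: the same ketene acetal is reached by α-deprotonation of the deconjugated lactone. Setting out from aldehyde 8, indium-mediated Barbier allylation with methyl 3-(bromomethyl)but-3-enoate (In powder, THF/H2O) would give the hydroxy ester F1 as C6 epimers. Acid-catalysed lactonisation onto the unhindered ester (pyridinium p-toluenesulfonate, benzene, 60 °C) and chromatographic separation would give the 6S 4-methylidene lactone F2. LiN(i-Pr)2/t-BuMe2SiCl at −78 °C then removes a doubly activated C9 hydrogen, the only enolisable site, to give silyl ketene acetal 13, and heating and hydrolysis bring the route back at acid 15.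

2. Step 26. The allylic mesylate may ionise or be attacked at the alkene terminus (SN2′), which would erode the configuration at C14 and divert material to the primary allylic hydroperoxide. Fallback: a stereospecific displacement is given up for ionisation and separation. Setting out from the alcohol mixture 32 (steps 24 and 25 are then not needed), CBr4/PPh3 would give the allylic bromide F3. Silver-assisted perhydrolysis (AgOCOCF3, anhydrous H2O2, Et2O, 0 °C) passes through the allyl cation, and the 14S hydroperoxide is separated by HPLC from its C14 epimer and the primary regioisomer, coming back to the route at 36.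

3. Step 10. Protonation of the dienediolate may show poor facial selectivity, or occur at C17 to give the conjugated acid. Fallback: C9–H is set by syn addition of H–B instead of by protonation. Setting out from acid 15 (either C9 epimer or a mixture), KOt-Bu in DMSO at 25 °C would move the alkene into conjugation to give the C8=C9 conjugated acid F4. BH3·THF followed by NaBO3·4H2O would then reduce the acid and hydroborate both the C5=C6 and the tetrasubstituted C8=C9 alkene from the α face, anti to the 10β-methyl, with boron at C8, remote from the C11 oxygen. This would give 9α-H and 8α-OH and return to the route at triol 20, bypassing steps 10–12.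

**Further compounds**

F1 | step 9 | methyl (1R)-2-(1-hydroxy-5-methoxy-3-methylidene-5-oxopentyl)-1,3-dimethylcyclohex-2-ene-1-carboxylate (C6 epimers) | COC(=O)CC(=C)CC(O)C1=C(C)CCC[C@@]1(C)C(=O)OC
F2 | step 9 | methyl (1R)-1,3-dimethyl-2-[(2S)-4-methylidene-6-oxooxan-2-yl]cyclohex-2-ene-1-carboxylate | O=C1CC(=C)C[C@H](O1)C2=C(C)CCC[C@@]2(C)C(=O)OC
F3 | step 26 | C14 allylic bromide of the bis(triethylsilyl) series (C14 epimers) | C=C(CC[C@@H]1[C@@]2(C)CCC[C@@](C)(C(=O)OC)[C@@H]2[C@@H](O[Si](CC)(CC)CC)C[C@@]1(C)O[Si](CC)(CC)CC)C(Br)C[C@@H]1OC(=O)C=C1C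
F4 | step 10 | (5R,8aS)-5-(methoxycarbonyl)-2,5,8a-trimethyl-3,5,6,7,8,8a-hexahydronaphthalene-1-carboxylic acid (C8=C9 and C5=C6 alkenes) | OC(=O)C1=C(C)CC=C2[C@]1(C)CCC[C@@]2(C)C(=O)OC
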